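The clock here is 2.5 h, and I want to know how many half-lives it holds in each flask.

common to all: starting material 0.050 M
- epsilon: reagent 1.3 equiv; run made earlier
- theta: reagent 6.1 equiv; run made earlier
- ochre: reagent 1.10 equiv; time 2.5 h
- grey: reagent 2.20 equiv; time 2.5 h
- violet: reagent 4.40 equiv; time 2.5 h

| run | time / min | intermediate A / % | starting material / % | target / % | intermediate B / % | side product A / % |
|---|---|---|---|---|---|---|
| epsilon | 6.00 | 16 | 84 | 0 | 0 | 0 |
| epsilon | 15.0 | 27 | 70 | 2 | 1 | 1 |
| epsilon | 30.0 | 38 | 55 | 0 | 2 | 0 |
| epsilon | 50.0 | 46 | 47 | 4 | 6 | 0 |
| epsilon | 60.0 | 42 | 44 | 0 | 7 | 1 |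
| epsilon | 80.0 | 43 | 40 | 3 | 11 | 4 |
| epsilon | 120 | 38 | 36 | 4 | 14 | 2 |
| theta | 6.00 | 49 | 45 | 0 | 2 | 0 |
| theta | 15.0 | 67 | 17 | 2 | 3 | 1 |
| theta | 30.0 | 59 | 9 | 1 | 5 | 6 |
| theta | 50.0 | 46 | 7 | 5 | 10 | 11 |
| theta | 60.0 | 38 | 5 | 9 | 11 | 14 |
| theta | 80.0 | 28 | 3 | 13 | 14 | 22 |
| theta | 120 | 15 | 4 | 21 | 16 | 32 |

(scatter of a reading: 1.5 percentage points)

- the analysis behind the earlier runs scatters by 1.5 percentage points, standard deviation

- which of these there is most of at the end, counted by the starting material in it, ochre (side product A / target / starting material / intermediate A / intermediate B)
- which of these there is most of at the end, counted by the starting material in it, grey (side product A / target / starting material / intermediate A / intermediate B)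
- which of these there is most of at the end, counted by the starting material in it, violet (side product A / target / starting material / intermediate A / intermediate B)
- how much there is at the end of the one of these that leads, in percent of the starting material charged: ochre
- how much there is at the end of the one of these that leads, in percent of the starting material charged: grey
- how much there is at the end of the one of these that leads, in percent of the starting material charged: violet

In the first instants, starting material meets reagent and becomes intermediate A. Epsilon loses 16.0% of it in 6.00 min, which, scaled to the reagent of ochre, reads as a half-life of about 28.2 min, shorter than the time.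

In the middle the starting material of epsilon flattens, 47% at 50.0 min and 36% at 120 min, so I watch its sum with intermediate A as one pool. Over those readings the epsilon pool loses 0.00326 min⁻¹. From 30.0 min to 120 min the theta pool loses 0.0142 min⁻¹, which is faster. I take the loss as pseudo-first-order at a fixed charge and interpolate it linearly in equivalents. Ochre gets 4.11 h, grey 2.18 h and violet 1.12 h. This is the pool half-life: the time in which starting material plus intermediate A together halve at that charge.

At the end the clock holds 0.608 half-lives in ochre, 1.15 in grey and 2.23 in violet, so I reckon pools of 65.6%, 45.1% and 21.3%. I count from zero, across the forming time, so I expect these a little low.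

Ochre has less reagent than epsilon, where the two stood about level at 120 min, so I put starting material ahead in ochre; grey has more, so I put intermediate A ahead in grey. Theta counts 1.64 half-lives at 80.0 min, with intermediate A ahead of side product A, and 2.45 at 120 min, with side product A ahead. The violet count lies between them, nearer the later, so I commit to side product A in violet.

The forecast says starting material at 41% in ochre, intermediate A at 37% in grey and intermediate A at 24% in violet, and of violet it writes “This is a close call”. We part on violet.

The flasks give starting material at 40.9% in ochre, intermediate A at 33.5% in grey and side product A at 27.3% in violet, where intermediate A stands at 19.0%.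

    starting material + reagent ⇌ intermediate A (K = 41.6 M⁻¹, k = 28.1 M⁻¹ h⁻¹)
    intermediate C → target (k = 0.706 h⁻¹)
    reagent + intermediate A ⇌ intermediate C (K = 71.0 M⁻¹, k = 3.37 M⁻¹ h⁻¹)
    intermediate A → intermediate B (k = 0.233 h⁻¹)
    intermediate C → side product A (k = 1.02 h⁻¹)
    intermediate B → side product B (k = 0.155 h⁻¹)

In ochre the passing of starting material and reagent into intermediate A did half of its turnover up to the end by 0.302 h, and at the end intermediate A was made more slowly than it was used, at a ratio of 0.357. In violet intermediate A fell from 63.0% at 0.500 h to 19.0% at 2.50 h, while intermediate C stood at 14.0% at 1.25 h and side product A rose from 13.4% then to 27.3%. The pools end at 72.5% in ochre, 50.1% in grey and 22.6% in violet.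

For ochre read at 1.0 h, 4.11 h counts 0.243 half-lives and a pool of 84.5%. Ochre at that time holds a pool of 89.5%, of which 50.0% is starting material.

The runs stem from a simulated flask on assumed constants.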